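The target consists of three 8-methoxy-1-naphthol units held together by two biaryl bonds: on the middle unit, C2 and C4 of the phenolic ring (ortho and para to the C1 hydroxyl) are each attached to C2 of a terminal unit. Both bonds are disconnected together, back to 8-methoxy-1-naphthol and two molecules of its 4-bromo derivative. One anodic dehydrogenative cross-coupling oxidises the middle naphthol twice and traps it twice with the bromo naphthol, whose only open ortho/para carbon is C2. The two coupling partners come from 1,8-dihydroxynaphthalene in two steps; the bromines that block C4 of the terminal rings are removed by hydrogenolysis at the end.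

Key step: step 3

Assumption: neither biaryl axis is configurationally stable at room temperature (no axis has more than two small ortho substituents, and the SMILES carries no stereodescriptor), so the target is treated as one stereochemically undefined compound.

Step 1
Reactants: 1 1,8-dihydroxynaphthalene; 2 iodomethane
Product: 3 8-methoxy-1-naphthol
Conditions: MeI (1.1 equiv), K2CO3 (1.1 equiv), acetone, reflux, N2
Reagents that add atoms: iodomethane (2), CI
Why: Williamson ether synthesis on the hydrogen-bond-stabilised monoanion of the peri-diol; after the first methylation the remaining hydroxyl is tied up in an O–H···OMe peri hydrogen bond and is far less nucleophilic under K2CO3, so alkylation should stop at the monoether.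

Step 2
Reactants: 3 8-methoxy-1-naphthol; 4 N-bromosuccinimide
Product: 5 4-bromo-8-methoxy-1-naphthol
Conditions: NBS (1.0 equiv), MeCN, −20 to 0 °C, dark
Reagents that add atoms: N-bromosuccinimide (4), O=C1CCC(=O)N1Br
Why: Electrophilic aromatic bromination should go to C4, para to the free hydroxyl, because the phenol ring is the more activated ring (the OH donates its hydrogen bond to the peri methoxy oxygen, which strengthens O1 and weakens O8 as a donor) and NBS in a polar solvent favours para over ortho attack on phenols.

Step 3
Reactants: 3 8-methoxy-1-naphthol (1 equiv); 5 4-bromo-8-methoxy-1-naphthol (2 equiv consumed, 6 equiv charged)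
Product: 8 4,4''-dibromo-8,8',8''-trimethoxy-[2,2':4',2''-ternaphthalene]-1,1',1''-triol, via 4,2'-linked bromo binaphthol 6 (not isolated), via 2,2'-linked bromo binaphthol 7 (not isolated)
Conditions: undivided cell, boron-doped diamond anode, Pt cathode, constant current (about 5 mA cm−2, about 4 F per mol of 3); 5 and methyltributylammonium methyl sulfate (0.1 M) in 1,1,1,3,3,3-hexafluoropropan-2-ol (HFIP)/MeOH 9:1, 50 °C; 3 added by syringe pump in step with the charge passed; then HFIP distilled off, excess 5 recovered and 8 purified by chromatography
Reagents that add atoms: none
Why: Proposed new method: at the anode the most electron-rich phenol, 3, should lose an electron and a proton to give an HFIP-solvated naphthoxyl radical with spin at C2 and C4, which is attacked by the free C2 of the excess, less oxidisable partner 5, and loss of a second electron and proton rearomatises to biaryl 6 (bond at C4) or 7 (bond at C2); both dimers are more electron-rich than either monomer, so they should be re-oxidised and trapped by a second molecule of 5 at the one ortho or para carbon left on the middle ring, converging on 8. The closest known reaction type is the anodic dehydrogenative phenol–phenol and phenol–arene cross-coupling in HFIP at boron-doped diamond, including twofold couplings to meta-terphenyl-2,2''-diols; new here is a twofold hetero-coupling in which a 1-naphthol is the doubly oxidised middle partner. No ring is closed and no stereocentre is formed, since both new bonds are aryl–aryl bonds with freely rotating axes. The step needs cross- instead of homo-coupling and substitution of the middle ring at C2 and C4 only: the C4 bromine of 5 leaves C2 as its single reactive carbon and raises its oxidation potential, while its excess and the metered addition of 3 disfavour the 4,4'-dimer of 3. Chain growth should end at 8 because every ortho and para carbon of its three phenolic rings is substituted, and the charge is limited to the four electrons required so that the trimer is not oxidised further.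

Step 4
Reactants: 8 4,4''-dibromo-8,8',8''-trimethoxy-[2,2':4',2''-ternaphthalene]-1,1',1''-triol
Product: 9 8,8',8''-trimethoxy-[2,2':4',2''-ternaphthalene]-1,1',1''-triol (target CNP0482979.0)
Conditions: H2 (1 atm), Pd/C (10 wt%), NaOAc (2.5 equiv), THF/MeOH, rt
Reagents that add atoms: none
Why: Palladium-catalysed hydrogenolysis of aryl C–Br bonds (hydrodehalogenation) is fast at one atmosphere when the HBr is buffered, and naphthalene rings, aryl methyl ethers and free phenols should be untouched at room temperature.

Compound list
1 | 1,8-dihydroxynaphthalene | Oc1cccc2cccc(O)c12 | starting material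
2 | iodomethane | CI | starting material
3 | 8-methoxy-1-naphthol | COc1cccc2cccc(O)c12 | intermediate
4 | N-bromosuccinimide | O=C1CCC(=O)N1Br | starting material
5 | 4-bromo-8-methoxy-1-naphthol | COc1cccc2c(Br)ccc(O)c12 | intermediate
6 | 4-bromo-2-(4-hydroxy-5-methoxynaphthalen-1-yl)-8-methoxynaphthalen-1-ol (middle C4 to terminal C2; formed in the cell) | COc1cccc2c(-c3cc(Br)c4cccc(OC)c4c3O)ccc(O)c12 | intermediate
7 | 4-bromo-8,8'-dimethoxy-[2,2'-binaphthalene]-1,1'-diol (middle C2 to terminal C2; formed in the cell) | COc1cccc2ccc(-c3cc(Br)c4cccc(OC)c4c3O)c(O)c12 | intermediate
8 | 4,4''-dibromo-8,8',8''-trimethoxy-[2,2':4',2''-ternaphthalene]-1,1',1''-triol | COc1cccc2c(Br)cc(-c3cc(-c4cc(Br)c5cccc(OC)c5c4O)c4cccc(OC)c4c3O)c(O)c12 | intermediate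
9 | 8,8',8''-trimethoxy-[2,2':4',2''-ternaphthalene]-1,1',1''-triol | COc1cccc2ccc(-c3cc(-c4ccc5cccc(OC)c5c4O)c4cccc(OC)c4c3O)c(O)c12 | target

Total step count: 4
Longest linear sequence: 4 steps (1 → 3 → 5 → 8 → 9)

Steps most likely to fail

1. Step 3 (proposed new method). What may go wrong: homo-coupling of the unblocked naphthol through C4, anodic oxidation of the bromo partner whenever the unblocked one runs short, capture of the oxidised naphthol by methanol, or over-oxidation of the electron-rich coupling products to quinoid material. The fallback uses known chemistry, sets out from 3 and 5 and returns at 9. Compound 5 is iodinated at its only open phenol-ring carbon (N-iodosuccinimide, MeCN, 0 °C) to give 4-bromo-2-iodo-8-methoxy-1-naphthol F1. This is protected (NaH, chloromethyl methyl ether, THF/DMF, 0 °C) as 4-bromo-2-iodo-8-methoxy-1-(methoxymethoxy)naphthalene F2. Compound 3 is protected in the same way as 8-methoxy-1-(methoxymethoxy)naphthalene F3. Acetal-directed ortho-lithiation at C2 (n-BuLi, TMEDA, THF, 0 °C) and a quench with 2-isopropoxy-4,4,5,5-tetramethyl-1,3,2-dioxaborolane should give 2-[8-methoxy-1-(methoxymethoxy)naphthalen-2-yl]-4,4,5,5-tetramethyl-1,3,2-dioxaborolane F4. A twofold Suzuki–Miyaura coupling of F2 with F4 (2.5 equiv; Pd(OAc)2, SPhos, K3PO4, toluene/water, 90 °C) should give 8,8',8''-trimethoxy-1,1',1''-tris(methoxymethoxy)-2,2':4',2''-ternaphthalene F5. HCl in MeOH/THF then removes the three acetals and gives 9 directly, so 8 is bypassed.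

2. Step 2. What may go wrong: competing attack at C2 and double bromination, giving isomer mixtures that are hard to separate. The fallback sets out from 3 and returns at 5. Two equivalents of NBS in MeCN fill both C2 and C4 of the phenol ring and give 2,4-dibromo-8-methoxy-1-naphthol F6. This is protected (NaH, chloromethyl methyl ether, THF/DMF) as 2,4-dibromo-8-methoxy-1-(methoxymethoxy)naphthalene F7. Chelation-controlled bromine–lithium exchange at the bromine next to the acetal oxygen (n-BuLi, 1.0 equiv, THF, −78 °C) and a MeOH quench should give 4-bromo-8-methoxy-1-(methoxymethoxy)naphthalene F8. HCl in MeOH then releases 5.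

3. Step 4. What may go wrong: stalling after the first C–Br cleavage through poor solubility or catalyst poisoning, or partial saturation of a naphthalene ring if the reaction is forced. The fallback sets out from 8 and returns at 9. It replaces surface hydrogenolysis by a radical chain reduction: Bu3SnH (2.5 equiv) and azobisisobutyronitrile in toluene at 90 °C, in which each aryl radical takes hydrogen from the tin hydride under neutral conditions, followed by a KF wash to remove tin residues.

Further compounds
F1 | step 3 | 4-bromo-2-iodo-8-methoxy-1-naphthol | COc1cccc2c(Br)cc(I)c(O)c12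
F2 | step 3 | 4-bromo-2-iodo-8-methoxy-1-(methoxymethoxy)naphthalene | COCOc1c(I)cc(Br)c2cccc(OC)c12
F3 | step 3 | 8-methoxy-1-(methoxymethoxy)naphthalene | COCOc1cccc2cccc(OC)c12
F4 | step 3 | 2-[8-methoxy-1-(methoxymethoxy)naphthalen-2-yl]-4,4,5,5-tetramethyl-1,3,2-dioxaborolane | COCOc1c(B2OC(C)(C)C(C)(C)O2)ccc2cccc(OC)c12
F5 | step 3 | 8,8',8''-trimethoxy-1,1',1''-tris(methoxymethoxy)-2,2':4',2''-ternaphthalene | COc1cccc2ccc(-c3cc(-c4ccc5cccc(OC)c5c4OCOC)c4cccc(OC)c4c3OCOC)c(OCOC)c12
F6 | step 2 | 2,4-dibromo-8-methoxy-1-naphthol | COc1cccc2c(Br)cc(Br)c(O)c12
F7 | step 2 | 2,4-dibromo-8-methoxy-1-(methoxymethoxy)naphthalene | COCOc1c(Br)cc(Br)c2cccc(OC)c12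
F8 | step 2 | 4-bromo-8-methoxy-1-(methoxymethoxy)naphthalene | COCOc1ccc(Br)c2cccc(OC)c12
F0 | step 4 | none | none
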